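## Retrosynthetic overview
- The target is a trans-2,4-flavan-4-ol. The pyran ring is closed last, by an intramolecular Mitsunobu C2–O1 etherification with inversion, from a 1,3-anti-diol.
- That diol comes from a substrate-controlled anti-reduction (Evans–Saksena) of a β-hydroxy aryl ketone. The ketone is made from an aryllithium and the Weinreb amide of (R)-3-hydroxy-3-phenylpropanoate, which supplies C2 from the chiral pool.
- The key step is an aromatic Claisen [3,3] rearrangement of an aryl 1,1-dimethylallyl ether. It forms the C8–prenyl bond and gives 2-prenyl-3,5-dimethoxyphenol, and it is done first.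
- Order of construction: arene prenylation, then the acyclic C–C bond and the C4 stereocenter, then the heterocycle.

Assumptions (one line): (R)-ethyl 3-hydroxy-3-phenylpropanoate is purchasable in high ee; directed lithiation of the MOM ether occurs at C6 (between OMOM and OMe).

## Route

**Step 1**
Reactants: 1 (3,5-dimethoxyphenol); 2 (3-chloro-3-methylbut-1-yne)
Product: 3 (1-(2-methylbut-3-yn-2-yloxy)-3,5-dimethoxybenzene)
Conditions: K2CO3, KI, CuI (cat.), acetone, 60 °C
Reagents that add atoms: 3-chloro-3-methylbut-1-yne, CC(C)(Cl)C#C
Why: Cu-assisted O-alkylation (Williamson-type) of the phenoxide with the tertiary propargylic chloride gives the aryl propargyl ether, a precursor of the 1,1-dimethylallyl ether.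

**Step 2**
Reactants: 3
Product: 4 (1-(2-methylbut-3-en-2-yloxy)-3,5-dimethoxybenzene)
Conditions: H2 (1 atm), Lindlar catalyst, quinoline, EtOAc, rt
Reagents that add atoms: none
Why: Lindlar semihydrogenation stops at the terminal alkene and leaves the aryl ethers intact. This makes the 1,1-dimethylallyl ether needed to deliver a normal prenyl group in the Claisen step.

**Step 3**
Reactants: 4
Product: 5 (2-(3-methylbut-2-en-1-yl)-3,5-dimethoxyphenol, "2-prenyl-3,5-dimethoxyphenol")
Conditions: PhNEt2, 140 °C, sealed tube, 3 h
Reagents that add atoms: none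
Why: Aromatic Claisen rearrangement (key step). The weak tertiary allylic C–O bond makes [3,3] shift easy. The new C–C bond forms at the vinyl CH2 terminus, so the product is prenyl rather than reverse-prenyl. Both ortho positions of the symmetric phenol are equivalent, so regiochemistry is not an issue. Dienone tautomerization restores the phenol.

**Step 4**
Reactants: 5; 6 (chloromethyl methyl ether, MOMCl)
Product: 7 (1-(methoxymethoxy)-2-prenyl-3,5-dimethoxybenzene)
Conditions: MOMCl, i-Pr2NEt, CH2Cl2, 0 °C to rt
Reagents that add atoms: MOMCl, COCCl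
Why: O-Alkylation protects the phenol and installs a strong ortho-directing group for the next lithiation. The prenyl alkene is untouched.

**Step 5**
Reactants: 8 ((R)-ethyl 3-hydroxy-3-phenylpropanoate); 9 (N,O-dimethylhydroxylamine hydrochloride)
Product: 10 ((R)-3-hydroxy-N-methoxy-N-methyl-3-phenylpropanamide)
Conditions: i-PrMgCl (4 equiv), THF, −20 to 0 °C
Reagents that add atoms: MeNH(OMe)·HCl, CNOC.Cl
Why: Magnesium-amide aminolysis of the ester (Weinreb amidation) tolerates the free β-alkoxide. The chiral pool carbinol stereocenter is untouched and remains (R).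

**Step 6**
Reactants: 7 (2.5 equiv); 10 (1 equiv)
Product: 11 ((R)-3-hydroxy-1-[2-(methoxymethoxy)-4,6-dimethoxy-3-prenylphenyl]-3-phenylpropan-1-one)
Conditions: n-BuLi (2.5 equiv), THF, −78 to −20 °C, then add 10 at −78 °C to 0 °C
Reagents that add atoms: none (n-BuLi leaves no atoms in the product)
Why: Directed ortho-metalation at C6, the position flanked by OMOM and OMe, gives the aryllithium. It adds once to the Weinreb amide, whose stable chelated tetrahedral intermediate prevents over-addition; the first equivalent of base only deprotonates the OH. C6 becomes C4a of the chroman, so the C5-OMe and C8a-O pattern is set.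

**Step 7**
Reactants: 11
Product: 12 ((R)-1-(2-hydroxy-4,6-dimethoxy-3-prenylphenyl)-3-hydroxy-3-phenylpropan-1-one)
Conditions: ZnBr2, n-PrSH, CH2Cl2, 0 °C, 10 min
Reagents that add atoms: none (the MOM group is lost as CH3OCH2SPr)
Why: Mild Lewis-acid thiolysis removes the MOM group without acid-promoted dehydration of the β-hydroxy ketone. The ortho-acyl group deactivates the ring toward side reactions.

**Step 8**
Reactants: 12
Product: 13 ((1R,3R)-1-(2-hydroxy-4,6-dimethoxy-3-prenylphenyl)-3-phenylpropane-1,3-diol)
Conditions: Me4NBH(OAc)3 (5 equiv), MeCN/AcOH 1:1, −20 °C to rt, 48 h; quench with aqueous Rochelle salt/NaHCO3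
Reagents that add atoms: none (only hydride and H are added)
Why: Evans–Saksena reduction. The β-alkoxide exchanges onto boron and delivers hydride intramolecularly through a chair transition state, giving the 1,3-anti-diol. The achiral reagent is controlled by the existing (R) carbinol, so C4 is formed R, the (R,R)-anti diol.

**Step 9**
Reactants: 13
Product: 14 (target, (2S,4R)-5,7-dimethoxy-8-prenylflavan-4-ol)
Conditions: PPh3 (1.5 equiv), DIAD (1.5 equiv), THF, 0 °C to rt
Reagents that add atoms: none (PPh3 and DIAD leave as Ph3P=O and the hydrazide)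
Why: Intramolecular Mitsunobu 6-exo SN2 of the phenoxide on the less hindered C2 benzylic alcohol inverts C2 from R to S, while C4 (R) is not touched. This gives 2,4-trans, matching the (2S,4R) target.

**Check against the target SMILES**
- Ring sizes and substituents: the product has a 2-phenylchroman, 4-OH, 5-OMe, 7-OMe and 8-prenyl. C4a sits between C5-OMe and C8a–O, and the prenyl group is adjacent to both C7-OMe and C8a–O.
- Configuration: C2 is S and C4 is R, which is trans.
- Formula: C22H26O4.

## Compound list
1 | 3,5-dimethoxyphenol | COc1cc(O)cc(OC)c1 | starting material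
2 | 3-chloro-3-methylbut-1-yne | CC(C)(Cl)C#C | starting material
3 | 1-(2-methylbut-3-yn-2-yloxy)-3,5-dimethoxybenzene | COc1cc(OC(C)(C)C#C)cc(OC)c1 | intermediate
4 | 1-(2-methylbut-3-en-2-yloxy)-3,5-dimethoxybenzene | COc1cc(OC(C)(C)C=C)cc(OC)c1 | intermediate
5 | 2-prenyl-3,5-dimethoxyphenol | COc1cc(O)c(CC=C(C)C)c(OC)c1 | intermediate
6 | chloromethyl methyl ether (MOMCl) | COCCl | starting material
7 | 1-(methoxymethoxy)-2-prenyl-3,5-dimethoxybenzene | COCOc1cc(OC)cc(OC)c1CC=C(C)C | intermediate
8 | (R)-ethyl 3-hydroxy-3-phenylpropanoate | CCOC(=O)C[C@@H](O)c1ccccc1 | starting material (chiral pool)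
9 | N,O-dimethylhydroxylamine hydrochloride | CNOC.Cl | starting material
10 | (R)-3-hydroxy-N-methoxy-N-methyl-3-phenylpropanamide | CON(C)C(=O)C[C@@H](O)c1ccccc1 | intermediate
11 | (R)-3-hydroxy-1-[2-(methoxymethoxy)-4,6-dimethoxy-3-prenylphenyl]-3-phenylpropan-1-one | COCOc1c(CC=C(C)C)c(OC)cc(OC)c1C(=O)C[C@@H](O)c1ccccc1 | intermediate
12 | (R)-1-(2-hydroxy-4,6-dimethoxy-3-prenylphenyl)-3-hydroxy-3-phenylpropan-1-one | COc1cc(OC)c(C(=O)C[C@@H](O)c2ccccc2)c(O)c1CC=C(C)C | intermediate
13 | (1R,3R)-1-(2-hydroxy-4,6-dimethoxy-3-prenylphenyl)-3-phenylpropane-1,3-diol | COc1cc(OC)c([C@H](O)C[C@@H](O)c2ccccc2)c(O)c1CC=C(C)C | intermediate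
14 | (2S,4R)-5,7-dimethoxy-8-prenylflavan-4-ol | COc1cc(OC)c2c(c1CC=C(C)C)O[C@H](c1ccccc1)C[C@H]2O | target

## Summary
Total steps: 9. Longest linear sequence: 8 (steps 1, 2, 3, 4, 6, 7, 8, 9; step 5 is a parallel branch).

Three steps most likely to fail:
1. **Step 8 (anti-reduction).** The 2-hydroxy-4,6-dimethoxyaryl ketone is a deactivated, H-bonded vinylogous ester, and the electron-rich benzylic diol is acid-labile in AcOH. Fallback: close the ring first by intramolecular Mitsunobu of 12 to the (2S)-flavanone, reduce with NaBH4 to the cis-(2S,4S)-alcohol, then invert C4 with 4-nitrobenzoic acid under Mitsunobu conditions followed by K2CO3/MeOH.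
2. **Step 9 (Mitsunobu cyclization).** Competing activation or ionization at the electron-rich C4 benzylic alcohol, or partial racemization at C2, could occur. Fallback: do a stepwise closure by selective C2 mesylation (MsCl, Et3N, −20 °C) and then Cs2CO3/DMF SN2 by the phenoxide.
3. **Step 6 (lithiation and acylation).** Deprotonation may occur at C4 (between the two OMe groups) instead of C6. Fallback: ortho-brominate phenol 5 selectively (NBS, i-Pr2NH), protect it as the MOM ether, and generate a regiodefined aryllithium by Br/Li exchange (t-BuLi) before the same Weinreb acylation.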